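The retrosynthesis first puts the five phenols back as benzyl ethers. It then cuts O1–C2 of ring C, which opens the chroman to an (R)-1,1,3-triarylpropane with a free ring A phenol. After that it cuts the ring P–acyl bond, C4–H, C4–ring P and C2–C3.
The key step is possible because C2 is a benzylic CH2 para to the 4'-oxygen of ring B. Loss of hydride from C2 leaves a para-alkoxybenzyl cation, and the phenol oxygen on C8a of ring A (the later O1) can reach it through a six-membered ring.
In the forward direction rings A, B and P are bought as arenes. The C4–C3–C2 chain is joined by aldol condensation and saturated, ring P is added to the C4 ketone, and the side-chain ketone is put on ring P. Ring C is the only ring made and closes in the penultimate step.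
The side-chain ketone goes in before the oxidation because it lowers the donor strength of ring P next to the competing C4–H. It also lets the route end with a neutral hydrogenolysis, not an acid-mediated acylation of an epimerisable polyphenol.
C4 (R) comes from a chiral-phosphoric-acid-catalysed transfer hydrogenation of an ortho-quinone methide. C2 (R) is relayed from C4 in the ring closure (2,4-cis).
Key step: step 9

Remark: rotation about the bond from C4 to ring P is hindered in the 2,4-cis series, so the chromans may appear as two slowly interconverting rotamers; the target carries no axial descriptor and none is controlled.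
Remark: the absolute sense of induction in step 5 is established on the first run; the configuration of the product is to be checked at that stage, and the two enantiomers of the acid are equally available.

Step 1
Reactants: 1 1-[4-(benzyloxy)-2-hydroxyphenyl]ethanone; 2 4-(benzyloxy)benzaldehyde
Product: 3 (E)-1-[4-(benzyloxy)-2-hydroxyphenyl]-3-[4-(benzyloxy)phenyl]prop-2-en-1-one
Conditions: KOH (50 % aq), EtOH, rt; then dilute HCl
Reagents that add atoms: none
Why: Claisen–Schmidt aldol condensation, in which the acetophenone enolate adds to the non-enolisable aldehyde and loss of water gives the conjugated (E)-enone, joining C3 to C2, while the chalcone should crystallise on acidification before it can close to the flavanone.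

Step 2
Reactants: 3 (E)-1-[4-(benzyloxy)-2-hydroxyphenyl]-3-[4-(benzyloxy)phenyl]prop-2-en-1-one
Product: 4 1-[4-(benzyloxy)-2-hydroxyphenyl]-3-[4-(benzyloxy)phenyl]propan-1-one
Conditions: H2 (4 bar), RhCl(PPh3)3 (3 mol %), toluene/EtOH 1:1, 50 °C
Reagents that add atoms: none
Why: Homogeneous hydrogenation with RhCl(PPh3)3 saturates only the disubstituted enone C=C, whereas heterogeneous palladium would also cleave the aryl benzyl ethers, so C2 reaches the CH2 level that the key step needs.

Step 3
Reactants: 5 1,3,5-tris(benzyloxy)benzene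
Product: 6 2-bromo-1,3,5-tris(benzyloxy)benzene
Conditions: NBS (1.0 equiv), CH2Cl2, −40 °C → rt
Reagents that add atoms: N-bromosuccinimide, O=C1CCC(=O)N1Br
Why: Electrophilic aromatic bromination of a phloroglucinol triether, in which the three free positions are equivalent and the first bromine slows a second substitution, so one equivalent of NBS should stop at the monobromide.

Step 4
Reactants: 6 2-bromo-1,3,5-tris(benzyloxy)benzene; 4 1-[4-(benzyloxy)-2-hydroxyphenyl]-3-[4-(benzyloxy)phenyl]propan-1-one
Product: 8 rac-1-[4-(benzyloxy)-2-hydroxyphenyl]-3-[4-(benzyloxy)phenyl]-1-[2,4,6-tris(benzyloxy)phenyl]propan-1-ol, via aryllithium 7 (not isolated)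
Conditions: 6 (2.3 equiv), n-BuLi (2.2 equiv), THF, −78 °C; then 4 premixed with LaCl3·2LiCl (1.1 equiv) in THF, −78 → −20 °C; H2O quench, neutral work-up
Reagents that add atoms: none
Why: Bromine–lithium exchange gives 7 without the benzylic deprotonation and Wittig rearrangement that direct lithiation of 5 would risk; one equivalent of 7 is spent on the phenol of 4 and the next adds 1,2 to the ketone, whose activation by LaCl3·2LiCl favours addition over enolisation, forming the C4–ring P bond (the carbinol centre is racemic and is erased in step 5).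

Step 5
Reactants: 8 rac-1-[4-(benzyloxy)-2-hydroxyphenyl]-3-[4-(benzyloxy)phenyl]-1-[2,4,6-tris(benzyloxy)phenyl]propan-1-ol
Product: 10 5-(benzyloxy)-2-{(1R)-3-[4-(benzyloxy)phenyl]-1-[2,4,6-tris(benzyloxy)phenyl]propyl}phenol, via ortho-quinone methide 9 (not isolated)
Conditions: TRIP [3,3'-bis(2,4,6-triisopropylphenyl)-1,1'-binaphthyl-2,2'-diyl hydrogen phosphate, 10 mol %; the antipode that gives (R)-10], Hantzsch ester (diethyl 2,6-dimethyl-1,4-dihydropyridine-3,5-dicarboxylate, 1.5 equiv), 5 Å MS, toluene, 35 °C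
Reagents that add atoms: none
Why: Chiral-Brønsted-acid-catalysed asymmetric transfer hydrogenation, in which the acid dehydrates 8 to the ortho-quinone methide 9, holds its carbonyl oxygen and the N–H of the Hantzsch ester in one hydrogen-bonded assembly and lets hydride reach one face of C4 with rearomatisation of ring A, so that both enantiomers of 8 and any styrene formed by proton loss converge on (R)-10.

Step 6
Reactants: 10 5-(benzyloxy)-2-{(1R)-3-[4-(benzyloxy)phenyl]-1-[2,4,6-tris(benzyloxy)phenyl]propyl}phenol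
Product: 11 5-(benzyloxy)-2-{(1R)-3-[4-(benzyloxy)phenyl]-1-[2,4,6-tris(benzyloxy)phenyl]propyl}phenyl acetate
Conditions: Ac2O, Et3N, DMAP (cat), CH2Cl2, rt
Reagents that add atoms: acetic anhydride, CC(=O)OC(C)=O
Why: DMAP-catalysed O-acetylation, which blocks O-acylation of the phenol in step 7 and lowers the nucleophilicity of ring A so that ring P remains the only strongly activated arene.

Step 7
Reactants: 11 5-(benzyloxy)-2-{(1R)-3-[4-(benzyloxy)phenyl]-1-[2,4,6-tris(benzyloxy)phenyl]propyl}phenyl acetate; 12 9-phenylnonanoic acid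
Product: 14 5-(benzyloxy)-2-{(1R)-3-[4-(benzyloxy)phenyl]-1-[2,4,6-tris(benzyloxy)-3-(9-phenylnonanoyl)phenyl]propyl}phenyl acetate, via mixed anhydride 13 (not isolated)
Conditions: 12 (1.3 equiv), (CF3CO)2O (1.3 equiv), CH2Cl2, 0 °C, 30 min; then 11, 0 °C → rt
Reagents that add atoms: none
Why: Friedel–Crafts acylation with an acyl trifluoroacetate, in which 13 acylates the 1,3,5-trialkoxyarene ring P without a Lewis acid that could strip benzyl ethers, the two free positions of ring P are constitutionally equivalent, the far less activated rings A and B should not compete, and the first ketone shuts off a second acylation.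

Step 8
Reactants: 14 5-(benzyloxy)-2-{(1R)-3-[4-(benzyloxy)phenyl]-1-[2,4,6-tris(benzyloxy)-3-(9-phenylnonanoyl)phenyl]propyl}phenyl acetate
Product: 15 1-{2,4,6-tris(benzyloxy)-3-[(1R)-1-[4-(benzyloxy)-2-hydroxyphenyl]-3-[4-(benzyloxy)phenyl]propyl]phenyl}-9-phenylnonan-1-one
Conditions: K2CO3 (0.5 equiv), MeOH/THF 1:1, 0 °C → rt
Reagents that add atoms: none
Why: Carbonate-catalysed methanolysis (transesterification) of the aryl acetate frees the ring A phenol and leaves the hindered ketone, the benzyl ethers and the non-acidic C4–H untouched.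

Step 9
Reactants: 15 1-{2,4,6-tris(benzyloxy)-3-[(1R)-1-[4-(benzyloxy)-2-hydroxyphenyl]-3-[4-(benzyloxy)phenyl]propyl]phenyl}-9-phenylnonan-1-one
Product: 17 1-{2,4,6-tris(benzyloxy)-3-[(2R,4R)-7-(benzyloxy)-2-[4-(benzyloxy)phenyl]chroman-4-yl]phenyl}-9-phenylnonan-1-one, via benzylic cation 16 (not isolated)
Conditions: DDQ (1.1 equiv), 4 Å MS, benzene, rt → 50 °C, dark
Reagents that add atoms: none
Why: DDQ forms a charge-transfer complex with the 4-benzyloxyphenyl ring B and takes hydride from the C2 methylene, which leaves the para-alkoxybenzyl cation 16 (a quinoid oxocarbenium ion) paired with DDQH−; the ring A phenol oxygen then bonds to C2 and gives its proton to that anion. The closest known reaction type is the DDQ oxidative cyclisation of 1-(2-hydroxyaryl)-3-arylpropanes to flavans, one case of DDQ benzylic C–H cleavage followed by intramolecular oxygen capture. Ring C closes in the 6-exo-trig mode, because the C2=C1' bond of the quinoid form of 16 lies outside the new O1–C2–C3–C4–C4a–C8a ring. The new centre C2 is controlled by C4: in the half-chair transition state ring B lies equatorial and ring P pseudo-equatorial, since an axial ring P would push one of its ortho benzyloxy groups over ring C against the axial H2, so O1 should reach the face of 16 that gives the 2,4-cis (2R,4R) chroman. The step needs site selectivity for C2–H over the doubly benzylic C4–H, and the substrate secures it in three ways: C4–H is tertiary and walled in by the two ortho benzyloxy groups of ring P, allylic strain holds it close to the planes of rings A and P so that it overlaps poorly with either π system, and the ketone set on ring P in step 7 lowers the donor strength of that ring. The OCH2Ph groups and the terminal PhCH2 of the side chain carry no para donor on their own phenyl ring and should survive one equivalent of DDQ in the dark, while precipitation of the hydroquinone from benzene keeps the medium close to neutral and limits further oxidation of 17.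

Step 10
Reactants: 17 1-{2,4,6-tris(benzyloxy)-3-[(2R,4R)-7-(benzyloxy)-2-[4-(benzyloxy)phenyl]chroman-4-yl]phenyl}-9-phenylnonan-1-one
Product: 18 1-{2,4,6-trihydroxy-3-[(2R,4R)-7-hydroxy-2-(4-hydroxyphenyl)chroman-4-yl]phenyl}-9-phenylnonan-1-one
Conditions: H2 (1 atm), 10 % Pd/C, EtOAc/MeOH 1:1, rt, stopped at full debenzylation
Reagents that add atoms: none
Why: Catalytic hydrogenolysis of the five aryl benzyl ethers under neutral conditions, in which the secondary, ring-bound C2–O1 bond and the hindered, later hydrogen-bonded aryl ketone should react much more slowly, and the absence of acid or base leaves C2 and C4 unchanged.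

Compound list
1 | 1-[4-(benzyloxy)-2-hydroxyphenyl]ethanone | CC(=O)c1ccc(OCc2ccccc2)cc1O | starting material
2 | 4-(benzyloxy)benzaldehyde | O=Cc1ccc(OCc2ccccc2)cc1 | starting material
3 | (E)-1-[4-(benzyloxy)-2-hydroxyphenyl]-3-[4-(benzyloxy)phenyl]prop-2-en-1-one | O=C(/C=C/c1ccc(OCc2ccccc2)cc1)c1ccc(OCc2ccccc2)cc1O | intermediate
4 | 1-[4-(benzyloxy)-2-hydroxyphenyl]-3-[4-(benzyloxy)phenyl]propan-1-one | O=C(CCc1ccc(OCc2ccccc2)cc1)c1ccc(OCc2ccccc2)cc1O | intermediate
5 | 1,3,5-tris(benzyloxy)benzene | C(c1ccccc1)Oc1cc(OCc2ccccc2)cc(OCc2ccccc2)c1 | starting material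
6 | 2-bromo-1,3,5-tris(benzyloxy)benzene | Brc1c(OCc2ccccc2)cc(OCc2ccccc2)cc1OCc1ccccc1 | intermediate
7 | [2,4,6-tris(benzyloxy)phenyl]lithium (not isolated) | [Li]c1c(OCc2ccccc2)cc(OCc2ccccc2)cc1OCc1ccccc1 | intermediate
8 | rac-1-[4-(benzyloxy)-2-hydroxyphenyl]-3-[4-(benzyloxy)phenyl]-1-[2,4,6-tris(benzyloxy)phenyl]propan-1-ol | OC(CCc1ccc(OCc2ccccc2)cc1)(c1ccc(OCc2ccccc2)cc1O)c1c(OCc2ccccc2)cc(OCc2ccccc2)cc1OCc1ccccc1 | intermediate
9 | 3-(benzyloxy)-6-{3-[4-(benzyloxy)phenyl]-1-[2,4,6-tris(benzyloxy)phenyl]propylidene}cyclohexa-2,4-dien-1-one (not isolated; the two geometries interconvert through the protonated form) | O=C1C=C(OCc2ccccc2)C=CC1=C(CCc1ccc(OCc2ccccc2)cc1)c1c(OCc2ccccc2)cc(OCc2ccccc2)cc1OCc1ccccc1 | intermediate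
10 | 5-(benzyloxy)-2-{(1R)-3-[4-(benzyloxy)phenyl]-1-[2,4,6-tris(benzyloxy)phenyl]propyl}phenol | C(c1ccccc1)Oc1cc(OCc2ccccc2)c([C@@H](c2ccc(OCc3ccccc3)cc2O)CCc2ccc(OCc3ccccc3)cc2)c(OCc2ccccc2)c1 | intermediate
11 | 5-(benzyloxy)-2-{(1R)-3-[4-(benzyloxy)phenyl]-1-[2,4,6-tris(benzyloxy)phenyl]propyl}phenyl acetate | C(c1ccccc1)Oc1cc(OCc2ccccc2)c([C@@H](c2ccc(OCc3ccccc3)cc2OC(C)=O)CCc2ccc(OCc3ccccc3)cc2)c(OCc2ccccc2)c1 | intermediate
12 | 9-phenylnonanoic acid | OC(=O)CCCCCCCCc1ccccc1 | starting material
13 | 9-phenylnonanoic trifluoroacetic anhydride (not isolated) | O=C(CCCCCCCCc1ccccc1)OC(=O)C(F)(F)F | intermediate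
14 | 5-(benzyloxy)-2-{(1R)-3-[4-(benzyloxy)phenyl]-1-[2,4,6-tris(benzyloxy)-3-(9-phenylnonanoyl)phenyl]propyl}phenyl acetate | C(c1ccccc1)Oc1cc(OCc2ccccc2)c([C@@H](c2ccc(OCc3ccccc3)cc2OC(C)=O)CCc2ccc(OCc3ccccc3)cc2)c(OCc2ccccc2)c1C(=O)CCCCCCCCc1ccccc1 | intermediate
15 | 1-{2,4,6-tris(benzyloxy)-3-[(1R)-1-[4-(benzyloxy)-2-hydroxyphenyl]-3-[4-(benzyloxy)phenyl]propyl]phenyl}-9-phenylnonan-1-one | C(c1ccccc1)Oc1cc(OCc2ccccc2)c([C@@H](c2ccc(OCc3ccccc3)cc2O)CCc2ccc(OCc3ccccc3)cc2)c(OCc2ccccc2)c1C(=O)CCCCCCCCc1ccccc1 | intermediate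
16 | (3R)-1-[4-(benzyloxy)phenyl]-3-[4-(benzyloxy)-2-hydroxyphenyl]-3-[2,4,6-tris(benzyloxy)-3-(9-phenylnonanoyl)phenyl]propan-1-ylium, counter-ion DDQH− (not isolated) | C(c1ccccc1)Oc1cc(OCc2ccccc2)c([C@@H](c2ccc(OCc3ccccc3)cc2O)C[CH+]c2ccc(OCc3ccccc3)cc2)c(OCc2ccccc2)c1C(=O)CCCCCCCCc1ccccc1 | intermediate
17 | 1-{2,4,6-tris(benzyloxy)-3-[(2R,4R)-7-(benzyloxy)-2-[4-(benzyloxy)phenyl]chroman-4-yl]phenyl}-9-phenylnonan-1-one | C(c1ccccc1)Oc1cc(OCc2ccccc2)c([C@@H]2C[C@H](c3ccc(OCc4ccccc4)cc3)Oc3cc(OCc4ccccc4)ccc32)c(OCc2ccccc2)c1C(=O)CCCCCCCCc1ccccc1 | intermediate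
18 | 1-{2,4,6-trihydroxy-3-[(2R,4R)-7-hydroxy-2-(4-hydroxyphenyl)chroman-4-yl]phenyl}-9-phenylnonan-1-one | O=C(CCCCCCCCc1ccccc1)c1c(O)cc(O)c([C@@H]2C[C@H](c3ccc(O)cc3)Oc3cc(O)ccc32)c1O | target

Total step count: 10.
Longest linear sequence: 9 steps (1 → 3 → 4 → 8 → 10 → 11 → 14 → 15 → 17 → 18).

Steps most likely to fail

**Step 9.**
- What may go wrong:
  - Oxidation of the electron-rich free phenol of ring A, or hydride loss from C4, may run ahead of hydride loss from C2.
  - Hydride may be lost again from C2 of the product.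
  - Facial selectivity may be poor when O1 captures the planar cation.
- Fallback: it sets out from acetate 14, in which the ring A oxygen is masked and ring A is a weaker donor.
  - DDQ (2.5 equiv) in wet dioxane should carry C2 through the benzylic alcohol to the aryl ketone F1. This is the known oxidation of para-alkoxy alkylarenes in aqueous medium.
  - Corey–Bakshi–Shibata reduction with (R)-2-methyl-CBS-oxazaborolidine and BH3·SMe2 should give the (S)-benzylic alcohol F2 under reagent control. The ring P ketone is shielded by its two ortho benzyloxy groups.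
  - K2CO3 in MeOH frees the phenol to give the phenol alcohol F3.
  - An intramolecular Mitsunobu etherification (PPh3, DIAD, THF, 0 °C) closes O1–C2 with inversion and comes back to the route at 17. C2 is then set by the reagent and no longer depends on the conformation of a cation.

**Step 5.**
- What may go wrong: hydride transfer to the crowded C4 of the quinone methide may be slow, and discrimination between its two faces may be low.
- Fallback: it sets out from carbinol 8.
  - Ionic hydrogenation (Et3SiH, CF3CO2H, CH2Cl2, −20 °C) should give the racemic triarylpropane F4.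
  - Acylation with (1S)-camphanic chloride (Et3N, DMAP, CH2Cl2) gives two diastereomeric esters, which are separated by crystallisation or chromatography.
  - The (R)-configured camphanate F5 is saponified (LiOH, THF/H2O) and comes back to the route at 10.

**Step 4.**
- What may go wrong: the hindered, basic aryllithium may enolise the ketone instead of adding to it, and the labile carbinol may ionise too early during work-up.
- Fallback: it sets out from ketone 4 and arene 5 and forms the C4–ring P bond with reversed roles.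
  - NaBH4 (MeOH/THF, 0 °C) gives the benzylic alcohol F6.
  - A catalytic acid (Bi(OTf)3, 2 mol %, CH2Cl2, 0 °C) ionises it to the secondary ortho-quinone methide or benzylic cation, which is far less crowded than the ketone.
  - Arene 5 attacks this species as a π-nucleophile (Friedel–Crafts alkylation) to give the racemic triarylpropane F4.
  - F4 is resolved through the camphanate F5 as described for step 5 and comes back to the route at 10, by-passing 8.

Further compounds
F1 | step 9 | 5-(benzyloxy)-2-{(1R)-3-[4-(benzyloxy)phenyl]-3-oxo-1-[2,4,6-tris(benzyloxy)-3-(9-phenylnonanoyl)phenyl]propyl}phenyl acetate | C(c1ccccc1)Oc1cc(OCc2ccccc2)c([C@@H](c2ccc(OCc3ccccc3)cc2OC(C)=O)CC(=O)c2ccc(OCc3ccccc3)cc2)c(OCc2ccccc2)c1C(=O)CCCCCCCCc1ccccc1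
F2 | step 9 | 5-(benzyloxy)-2-{(1R,3S)-3-[4-(benzyloxy)phenyl]-3-hydroxy-1-[2,4,6-tris(benzyloxy)-3-(9-phenylnonanoyl)phenyl]propyl}phenyl acetate | C(c1ccccc1)Oc1cc(OCc2ccccc2)c([C@@H](c2ccc(OCc3ccccc3)cc2OC(C)=O)C[C@H](O)c2ccc(OCc3ccccc3)cc2)c(OCc2ccccc2)c1C(=O)CCCCCCCCc1ccccc1
F3 | step 9 | 1-{2,4,6-tris(benzyloxy)-3-[(1R,3S)-1-[4-(benzyloxy)-2-hydroxyphenyl]-3-[4-(benzyloxy)phenyl]-3-hydroxypropyl]phenyl}-9-phenylnonan-1-one | C(c1ccccc1)Oc1cc(OCc2ccccc2)c([C@@H](c2ccc(OCc3ccccc3)cc2O)C[C@H](O)c2ccc(OCc3ccccc3)cc2)c(OCc2ccccc2)c1C(=O)CCCCCCCCc1ccccc1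
F4 | step 5 | rac-5-(benzyloxy)-2-{3-[4-(benzyloxy)phenyl]-1-[2,4,6-tris(benzyloxy)phenyl]propyl}phenol | C(c1ccccc1)Oc1cc(OCc2ccccc2)c(C(c2ccc(OCc3ccccc3)cc2O)CCc2ccc(OCc3ccccc3)cc2)c(OCc2ccccc2)c1
F5 | step 5 | 5-(benzyloxy)-2-{(1R)-3-[4-(benzyloxy)phenyl]-1-[2,4,6-tris(benzyloxy)phenyl]propyl}phenyl (1S,4R)-4,7,7-trimethyl-3-oxo-2-oxabicyclo[2.2.1]heptane-1-carboxylate | C(c1ccccc1)Oc1cc(OCc2ccccc2)c([C@@H](c2ccc(OCc3ccccc3)cc2OC(=O)[C@@]23CC[C@@](C)(C(=O)O2)C3(C)C)CCc2ccc(OCc3ccccc3)cc2)c(OCc2ccccc2)c1
F6 | step 4 | rac-1-[4-(benzyloxy)-2-hydroxyphenyl]-3-[4-(benzyloxy)phenyl]propan-1-ol | OC(CCc1ccc(OCc2ccccc2)cc1)c1ccc(OCc2ccccc2)cc1O
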